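The route rests on disconnecting the aryl ether bond O1–C7a of the dihydrobenzofuran. In ring A, C7a lies para to C5, the carbon that bears the diol side chain, and ortho to the C7 methoxy group. With the first side-chain carbon held as a nitrile, C7a becomes an SNAr acceptor, and the crowded middle methoxy group of a bromoveratraldehyde-derived ring serves as leaving group. The precursor is an open-chain (1S,2S)-1,2-diarylpropan-1-ol whose two centres come from one transfer hydrogenation with dynamic kinetic resolution. Its alkoxide closes the five-membered ring in one operation without touching the C2–O bond, so both centres are carried over unchanged. The nitrile then grows into the erythro diol.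

Key step: step 4

Numbering used throughout, also for the open precursors: O1, C2, C3, C3a, C4–C7, C7a of 2,3-dihydro-1-benzofuran. Ring A is its benzo ring, ring B is the 3,4-dimethoxyphenyl group, and C1', C2', C3' are the side-chain carbons on C5.
Assumption: the sense of induction of both TsDPEN catalysts is assigned from the usual model, in which the (S,S) complex gives (S)-1-arylalkanols.

Step 1
Reactants: 1 3-bromo-4,5-dimethoxybenzaldehyde
Product: 3 3-bromo-4,5-dimethoxybenzonitrile, via aldoxime 2 (not isolated)
Conditions: NH2OH·HCl (1.2 equiv), DMSO, 100 °C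
Reagents that add atoms: hydroxylamine hydrochloride, NO.Cl
Why: One-pot aldehyde-to-nitrile conversion, in which condensation with hydroxylamine gives aldoxime 2 and this loses water in hot DMSO under the acid set free; no stereocentre is involved.

Step 2
Reactants: 3 3-bromo-4,5-dimethoxybenzonitrile; 4 1-(3,4-dimethoxyphenyl)propan-1-one
Product: 5 (±)-3-[1-(3,4-dimethoxyphenyl)-1-oxopropan-2-yl]-4,5-dimethoxybenzonitrile
Conditions: Pd2(dba)3 (1 mol %), Xantphos (2.5 mol %), K3PO4 (2.3 equiv), toluene, 80 °C
Reagents that add atoms: none
Why: Palladium-catalysed ketone α-arylation (Buchwald–Hartwig type), in which zerovalent palladium inserts into the C–Br bond, the enolate of 4 binds and reductive elimination forms C3–C3a; the mild phosphate base spares the nitrile, and the new centre is left racemic because it is labile and is set in step 3.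

Step 3
Reactants: 5 (±)-3-[1-(3,4-dimethoxyphenyl)-1-oxopropan-2-yl]-4,5-dimethoxybenzonitrile
Product: 6 3-[(1S,2S)-1-(3,4-dimethoxyphenyl)-1-hydroxypropan-2-yl]-4,5-dimethoxybenzonitrile
Conditions: RuCl[(S,S)-TsDPEN](p-cymene) (2 mol %), HCO2H/Et3N (1:2), MeCN, 40 °C
Reagents that add atoms: none
Why: Noyori asymmetric transfer hydrogenation with dynamic kinetic resolution, in which the amine-rich medium racemises the α-aryl ketone centre through its enolate, the (S,S) catalyst delivers hydride to the face that gives the (S)-aryl carbinol, and the (S)-ketone, for which this is also the Felkin–Anh face, should react faster, so that the product emerges as (1S,2S).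

Step 4
Reactants: 6 3-[(1S,2S)-1-(3,4-dimethoxyphenyl)-1-hydroxypropan-2-yl]-4,5-dimethoxybenzonitrile
Product: 9 (2S,3S)-2-(3,4-dimethoxyphenyl)-7-methoxy-3-methyl-2,3-dihydro-1-benzofuran-5-carbonitrile, via potassium alkoxide 7 (not isolated), via Meisenheimer adduct 8 (not isolated)
Conditions: KHMDS (1.0 equiv), THF, 0 °C; then NMP, 80 °C; then H2O
Reagents that add atoms: none
Why: Deprotonation gives potassium alkoxide 7, whose oxygen adds to C7a ipso to the methoxy group to give the cyano-stabilised Meisenheimer adduct 8, and loss of methoxide restores ring A (addition–elimination SNAr; the closest known type is the base-mediated exchange of the methoxy group of 2- and 4-methoxybenzonitriles for other alkoxides). The five-membered ring closes by a 5-exo-trig attack, counted on the C7a=C7 bond, which is the geometry common to benzo-fused five-ring SNAr closures. No stereocentre is created: the C2–O and C3–C3a bonds are not touched, so (1S,2S)-6 maps onto (2S,3S)-9 with ring B and the methyl group trans, and neither benzylic C–H is acidic enough to be removed under these conditions. The step needs site selectivity among four methoxy groups, and the substrate secures it, since only the C7a methoxy group is para to the nitrile, only it lies within reach of the tethered oxygen, and its two ortho neighbours twist it out of conjugation, which makes C7a more electrophilic and methoxide loss easier. The closure should be driven by the entropy of ring formation, by relief of crowding at C7a and by the push–pull conjugation that the now coplanar O1 gains with the para nitrile, so that return of methoxide is uphill.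

Step 5
Reactants: 9 (2S,3S)-2-(3,4-dimethoxyphenyl)-7-methoxy-3-methyl-2,3-dihydro-1-benzofuran-5-carbonitrile
Product: 12 1-[(2S,3S)-2-(3,4-dimethoxyphenyl)-7-methoxy-3-methyl-2,3-dihydro-1-benzofuran-5-yl]propane-1,2-dione, via N-lithio ketimine 10 (not isolated), via 2-ethoxy enone 11 (not isolated)
Conditions: ethyl vinyl ether, tBuLi, THF, −78 to 0 °C; then 9, −78 to 0 °C; then 2 M aq HCl, THF, rt
Reagents that add atoms: ethyl vinyl ether (used as 1-ethoxyvinyllithium), C=COCC; water, O
Why: Nucleophilic acylation with a metalated enol ether, in which addition of 1-ethoxyvinyllithium to the nitrile stops at N-lithio ketimine 10 and aqueous acid hydrolyses both the imine and the enol ether to unveil the 1,2-dione; C2 and C3 are not touched, and any reversible acid ionisation at C2 would only return the more stable trans ring.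

Step 6
Reactants: 12 1-[(2S,3S)-2-(3,4-dimethoxyphenyl)-7-methoxy-3-methyl-2,3-dihydro-1-benzofuran-5-yl]propane-1,2-dione
Product: 14 (1S,2R)-1-[(2S,3S)-2-(3,4-dimethoxyphenyl)-7-methoxy-3-methyl-2,3-dihydro-1-benzofuran-5-yl]propane-1,2-diol, via (R)-2-hydroxy ketone 13 (not isolated)
Conditions: RuCl[(R,R)-TsDPEN](p-cymene) (2 mol %), HCO2H/Et3N (5:2), 40 °C
Reagents that add atoms: none
Why: Noyori asymmetric transfer hydrogenation of an unsymmetrical 1-aryl-1,2-dione, in which the (R,R) catalyst first reduces the more reactive acetyl carbonyl to the (R)-carbinol 13 and then the aryl ketone to C1' (S) (same spatial sense, the descriptor changes because C2' outranks the aryl carbon), a catalyst-controlled sequence known to give anti (erythro) 1-arylpropane-1,2-diols, with the remote C2 and C3 playing no part.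

Compound list
1 | 3-bromo-4,5-dimethoxybenzaldehyde (5-bromoveratraldehyde) | COc1cc(C=O)cc(Br)c1OC | starting material
2 | (E)-3-bromo-4,5-dimethoxybenzaldehyde oxime | COc1cc(/C=N/O)cc(Br)c1OC | intermediate
3 | 3-bromo-4,5-dimethoxybenzonitrile | COc1cc(C#N)cc(Br)c1OC | intermediate
4 | 1-(3,4-dimethoxyphenyl)propan-1-one (3',4'-dimethoxypropiophenone) | CCC(=O)c1ccc(OC)c(OC)c1 | starting material
5 | (±)-3-[1-(3,4-dimethoxyphenyl)-1-oxopropan-2-yl]-4,5-dimethoxybenzonitrile | COc1ccc(C(=O)C(C)c2cc(C#N)cc(OC)c2OC)cc1OC | intermediate
6 | 3-[(1S,2S)-1-(3,4-dimethoxyphenyl)-1-hydroxypropan-2-yl]-4,5-dimethoxybenzonitrile | COc1ccc([C@@H](O)[C@H](c2c(OC)c(OC)cc(C#N)c2)C)cc1OC | intermediate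
7 | potassium alkoxide of 6 | COc1ccc([C@@H]([O-])[C@H](c2c(OC)c(OC)cc(C#N)c2)C)cc1OC.[K+] | intermediate
8 | potassium Meisenheimer adduct (C7a sp3, bearing O1 and OMe; charge on the cyano group) | COc1ccc([C@H]2OC3(OC)C(OC)=CC(=C=[N-])C=C3[C@@H]2C)cc1OC.[K+] | intermediate
9 | (2S,3S)-2-(3,4-dimethoxyphenyl)-7-methoxy-3-methyl-2,3-dihydro-1-benzofuran-5-carbonitrile | COc1ccc([C@H]2Oc3c(OC)cc(C#N)cc3[C@@H]2C)cc1OC | intermediate
10 | N-lithio ketimine from 9 and 1-ethoxyvinyllithium | COc1ccc([C@H]2Oc3c(OC)cc(C(=N[Li])C(=C)OCC)cc3[C@@H]2C)cc1OC | intermediate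
11 | 1-[(2S,3S)-2-(3,4-dimethoxyphenyl)-7-methoxy-3-methyl-2,3-dihydro-1-benzofuran-5-yl]-2-ethoxyprop-2-en-1-one | COc1ccc([C@H]2Oc3c(OC)cc(C(=O)C(=C)OCC)cc3[C@@H]2C)cc1OC | intermediate
12 | 1-[(2S,3S)-2-(3,4-dimethoxyphenyl)-7-methoxy-3-methyl-2,3-dihydro-1-benzofuran-5-yl]propane-1,2-dione | COc1ccc([C@H]2Oc3c(OC)cc(C(=O)C(C)=O)cc3[C@@H]2C)cc1OC | intermediate
13 | (2R)-1-[(2S,3S)-2-(3,4-dimethoxyphenyl)-7-methoxy-3-methyl-2,3-dihydro-1-benzofuran-5-yl]-2-hydroxypropan-1-one | COc1ccc([C@H]2Oc3c(OC)cc(C(=O)[C@@H](C)O)cc3[C@@H]2C)cc1OC | intermediate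
14 | (1S,2R)-1-[(2S,3S)-2-(3,4-dimethoxyphenyl)-7-methoxy-3-methyl-2,3-dihydro-1-benzofuran-5-yl]propane-1,2-diol | COc1ccc([C@H]2Oc3c(OC)cc([C@H](O)[C@@H](C)O)cc3[C@@H]2C)cc1OC | target

Total step count: 6. Longest linear sequence: 6 steps (1 to 14).

Steps most likely to fail

Step 4. The ipso attack may be too slow at a carbon that carries a poor leaving group. Intermolecular O-demethylation by the alkoxide, or addition of base to the nitrile, could then take over.
The fallback sets out from 6 and comes back at 9. It changes from SNAr to cross-coupling at the same carbon.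
- Sodium ethanethiolate in DMF at 100 °C should remove only the methyl group of the methoxy group para to the nitrile. This gives 3-[(1S,2S)-1-(3,4-dimethoxyphenyl)-1-hydroxypropan-2-yl]-4-hydroxy-5-methoxybenzonitrile F1.
- PhNTf2 and K2CO3 in acetone at room temperature should sulfonylate only the phenol, giving the corresponding aryl trifluoromethanesulfonate F2.
- Pd(OAc)2, 2-(di-tert-butylphosphino)-1,1'-binaphthyl and Cs2CO3 in toluene at 70 °C then close the same O1–C7a bond. This is an intramolecular palladium-catalysed aryl etherification, again with retention at C2, and gives 9.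

Step 3. Racemisation of the α-centre may be slower than hydride transfer. The dynamic resolution would then decay into a simple kinetic resolution, with loss of diastereo- and enantiopurity. The electron-rich, α-branched ketone may also be reduced sluggishly.
The fallback sets out from 5 and comes back at 6. It replaces catalyst control by substrate control followed by classical resolution.
- LiBH(sBu)3 in THF at −78 °C reduces 5 under Felkin–Anh control to racemic (1S*,2S*)-3-[1-(3,4-dimethoxyphenyl)-1-hydroxypropan-2-yl]-4,5-dimethoxybenzonitrile F3.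
- Esterification with (S)-2-methoxy-2-phenylacetic acid (DCC, DMAP, CH2Cl2) gives the (S)-2-methoxy-2-phenylacetate of the (1S,2S) alcohol F4 and the (S)-2-methoxy-2-phenylacetate of the (1R,2R) alcohol F5.
- The two esters are separated by chromatography or crystallisation, and LiOH in aqueous THF at room temperature cleaves F4 to 6.

Step 6. The second hydride transfer, to the electron-rich para-alkoxy aryl ketone, may stall. Its facial selectivity may also be incomplete, which would erode the erythro purity.
The fallback sets out from 12 and comes back at 14. It hands the second reduction to substrate control.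
- The transfer hydrogenation is run at 10 °C so that it stops after the acetyl carbonyl, and 13 is isolated.
- Zn(BH4)2 in Et2O at −20 °C then reduces the aryl ketone through a five-membered zinc chelate of the free hydroxyl and the carbonyl oxygen (Cram chelate model).
- Hydride is delivered from the side of the C2' hydrogen, which should give the anti diol 14.

Further compounds
F1 | step 4 | 3-[(1S,2S)-1-(3,4-dimethoxyphenyl)-1-hydroxypropan-2-yl]-4-hydroxy-5-methoxybenzonitrile | COc1ccc([C@@H](O)[C@H](c2c(O)c(OC)cc(C#N)c2)C)cc1OC
F2 | step 4 | 4-cyano-2-[(1S,2S)-1-(3,4-dimethoxyphenyl)-1-hydroxypropan-2-yl]-6-methoxyphenyl trifluoromethanesulfonate | COc1ccc([C@@H](O)[C@H](c2c(OS(=O)(=O)C(F)(F)F)c(OC)cc(C#N)c2)C)cc1OC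
F3 | step 3 | racemic (1S*,2S*)-3-[1-(3,4-dimethoxyphenyl)-1-hydroxypropan-2-yl]-4,5-dimethoxybenzonitrile (both enantiomers) | COc1ccc([C@@H](O)[C@H](c2c(OC)c(OC)cc(C#N)c2)C)cc1OC.COc1ccc([C@H](O)[C@@H](c2c(OC)c(OC)cc(C#N)c2)C)cc1OC
F4 | step 3 | (1S,2S)-2-(5-cyano-2,3-dimethoxyphenyl)-1-(3,4-dimethoxyphenyl)propyl (S)-2-methoxy-2-phenylacetate | COc1ccc([C@@H](OC(=O)[C@@H](OC)c3ccccc3)[C@H](c2c(OC)c(OC)cc(C#N)c2)C)cc1OC
F5 | step 3 | (1R,2R)-2-(5-cyano-2,3-dimethoxyphenyl)-1-(3,4-dimethoxyphenyl)propyl (S)-2-methoxy-2-phenylacetate | COc1ccc([C@H](OC(=O)[C@@H](OC)c3ccccc3)[C@@H](c2c(OC)c(OC)cc(C#N)c2)C)cc1OC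
F0 | step 6 | none | none
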